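## Structural features

The target is a (2S)-flavanone: a chroman-4-one in which benzo ring A is fused through C4a–C8a to a pyranone ring (O1, C2, C3, C4), with a 3,5-dihydroxyphenyl ring B on C2. Ring A is a fully differentiated phloroglucinol: one oxygen is the ring oxygen O1 on C8a, the other two are free hydroxyls on C5 and C7, and an all-E farnesyl chain (three trisubstituted alkenes) sits on C6 between them and para to O1, leaving C8 as the only aromatic C–H of that ring. C2 is the only stereocentre; it has no stereogenic neighbour, is benzylic and β to the C4 ketone, and is therefore lost by retro-oxa-Michael opening to the 2'-hydroxychalcone under base. The fragile parts are the farnesyl alkenes (no hydrogenation, no strong electrophilic oxidants, acid-induced cyclisation onto the flanking C5/C7 hydroxyls once these are free) and the electron-rich ring A, whose C8 and benzylic C4 positions invite cationic side reactions. The real difficulties are two: deciding which of the three ring A oxygens becomes O1 (6-farnesyl versus 8-farnesyl), and setting C2 as S on a molecule that tolerates neither base nor reducing or strongly oxidising reagents. The key step uses the fact that O1–C8a–C4a–C4 is the oxadiene of an ortho-quinone methide of ring A, with C4 derived from an aldehyde carbon on C4a, while C2–C3 with its aryl group is the vinyl group of a ring B styrene. Two corrections to the plan follow from the structure. First, C4 leaves the cycloaddition as a benzylic methyl ether, at the alcohol and not the acetal oxidation level (the aldehyde carbon gains a C–C bond), so one alcohol-to-ketone oxidation remains although no C–H oxidation is needed. Second, both ring B oxygens are meta to C2, so the styrene gets no electronic help and its ring, if protected as alkyl or acetal ethers, is a better π-nucleophile than its vinyl group; ring B is therefore carried as bis-TBS ether rather than bis-MOM ether.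

## Logic of the disconnections

20 ⇒ 19. The four O–protecting-group bonds are cut (two O–CH2OMe on ring A, two O–Si on ring B). All four phenols must be masked during the oxidation at C4 and the acid-catalysed ring formation, and one acidic methanolysis can remove both kinds of group. The forward step must be mild enough that the farnesyl chain does not cyclise onto the liberated C5/C7 hydroxyls and that C2 is not epimerised.

19 ⇒ 18 ⇒ 17. No skeletal bond is cut; the C4 ketone is traced back to the C4 alcohol and then to the C4 methyl ether, because that is the oxidation level at which the cycloaddition delivers C4. The gain is that both C4 epimers of 17 are usable. The forward steps need a solvolysis in which water captures the ring A-stabilised C4 cation faster than elimination or arylation, and an oxidant that leaves three trisubstituted alkenes alone.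

17 ⇒ 10 + 13 + 14. C3–C4 and O1–C2 are cut in a retro-hetero-Diels–Alder sense, and the C4–OMe bond goes back to 14. This removes the pyran ring and the only stereocentre in one operation and divides the molecule into two aromatic halves of similar size. The forward step needs a chiral acid that fixes C2, a styrene that beats the farnesyl alkenes and the aromatic rings to the cationic heterodiene, and protecting groups that survive a Brønsted acid; hence silyl ethers on 13 and only one free hydroxyl in 10.

10 ⇒ 8. The C4a–CHO bond is cut. In 8 the two positions ortho to the free hydroxyl are equivalent, so formylation can only give the 6-farnesyl pattern. The forward step must be ortho-selective and non-acidic.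

8 ⇒ 7 ⇒ 3 + 4. The aryl–allyl bond C6–C1'' and the O–Si bond are cut. The carbon between the two MOM ethers of 3 is the best site for directed lithiation, and the silyl ether marks the oxygen that later becomes O1. The forward coupling must take place at the α-carbon of 4 with retention of the 2E geometry.

3 ⇒ 2 ⇒ 1. The O–Si bond and two O–CH2 bonds are cut, which leads to a cheap symmetric triol. The price is a statistical bis-protection whose by-products must be separated and recycled.

13 ⇒ 12 ⇒ 11. The vinyl C=C bond (methylenation) and two O–Si bonds are cut, giving a commercial aldehyde. The forward steps are routine and only require a base-free work-up to keep the aryl silyl ethers.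

## Other disconnections considered

Alternative 1: The cut is C8a–O1 together with C4a–C4, so that ring A is joined to a preformed three-carbon chain that already carries ring B and the C2 oxygen. In the forward step CsF would release the aryne from the silyl triflate A2. The carboxylate of the (R)-β-silyloxy acid A3 adds through oxygen at the aryne carbon remote from the flanking MOM ether (C8a), and the aryl anion at C4a takes over the acyl group to give the hydroxy ketone A1.
- In its favour: the C2 configuration is bought in advance with A3, which is more secure than catalyst control in the chosen plan, and here the alternative is the better of the two. The regiochemistry follows the well-understood bias of 3-alkoxyarynes, C4 arrives as the ketone with no redox adjustment, and no Brønsted acid meets the farnesyl chain. After the key step three operations remain (desilylation, Mitsunobu closure of O1–C2 with inversion, MOM removal), equal to the chosen plan.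
- Against it: A2 needs an ortho-silyl triflate on the farnesylated ring, several steps beyond 8, and A3 needs its own asymmetric synthesis. The aryl anion may be protonated before the acyl shift. The β-oxygenated ketone can undergo β-elimination or retro-aldol cleavage on desilylation, which would erase the stereocentre.
- Comparison: the key step closes no ring and sets no stereocentre, so it is a fragment coupling, whereas the chosen cycloaddition makes the ring, two bonds and C2 at once. In step count the alternative would be longer by roughly three to five steps.

Alternative 2: The cut removes three bonds of ring A (C8–C8a, C6–C7, C4a–C8a). In the forward step the cyclobutenone A5 would open thermally to a vinylketene, add the siloxyalkyne A6 by [2+2] cycloaddition, reopen to a dienylketene and close by 6π-electrocyclisation to the phenol A4.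
- In its favour: A4 has the C8a hydroxyl free and the two oxygens flanking the farnesyl chain silylated, with complete regiocontrol and no statistical protection or organometallic allylation. On differentiation of the three oxygens it is the better plan. An all-silyl ring A would also suit the acidic cycloaddition and allow a fluoride-only final deprotection, which is gentler on the farnesyl chain than the acid of step 11.
- Against it: the disconnection does not touch the pyranone ring or C2. It is a route to the equivalent of 8 and must still be combined with a ring-forming, stereo-defining step, for which A4 could feed the chosen key step after formylation. A5 and A6 are not commercial and each needs several steps. Heating a farnesyl-substituted vinylketene invites intramolecular ketene–alkene cycloaddition.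
- Comparison: building a benzene ring that phloroglucinol supplies ready-made would cost roughly two to three steps more than steps 1–4.

Alternative 3: The cut is C2–C3. In the forward step the diazoketone A8 would give, with Rh2(PTTL)4, dirhodium tetrakis[N-phthaloyl-tert-leucinate] (divalent rhodium; whichever enantiomer leads to the 2S series), a carbenoid at C3 that inserts into the benzylic C–H of the ring B benzyl ether on O1, closing the pyranone ring to A7.
- In its favour: ring and stereocentre are formed directly at the ketone oxidation level, so only desilylation remains (one step against three), and the end game needs no acid. On both points the alternative is the better one. Like the chosen plan it relies on a chiral catalyst for C2, so the two are equal there.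
- Against it: an acceptor-only carbenoid is far less discriminating than a stabilised oxocarbenium ion. Oxonium ylide formation at O1 with benzyl shift to a benzofuranone, cyclopropanation of the three farnesyl alkenes and arene addition on ring B are all plausible. Enantiocontrol in six-membered insertions of this carbenoid class tends to be moderate. A8 requires a hindered 2,6-disubstituted benzoic acid, its activation, diazomethane, and a separate way to put the ring B benzyl group on the correct oxygen.
- Comparison: the alternative forms one bond where the chosen plan forms two. Its longer and more hazardous approach to A8 offsets the shorter end game.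

Key step: step 8

Assumption 1: "farnesyl" denotes the (2E,6E)-3,7,11-trimethyldodeca-2,6,10-trien-1-yl group throughout.
Assumption 2: the sense of induction of the chiral acid in step 8 cannot be predicted with confidence; the enantiomer of the acid that delivers the 2S series is identified from the first analysis of 19, and the route is written for it.

## Route

Step 1
Reactants: 1 phloroglucinol
Product: 2 3,5-bis(methoxymethoxy)phenol
Conditions: MOMCl (2.0 equiv), iPr2NEt (2.5 equiv), DMF, 0 °C → rt; chromatographic separation, mono- and tris-ethers recycled
Reagents that add atoms: chloromethyl methyl ether (MOMCl), COCCl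
Why: O-alkylation of the phenoxide with an α-chloro ether; the three hydroxyls are equivalent, so the bis-ether is the main component of a statistical mixture and is separated by polarity from the cheap, recyclable mono- and tris-ethers.

Step 2
Reactants: 2 3,5-bis(methoxymethoxy)phenol
Product: 3 [3,5-bis(methoxymethoxy)phenoxy]triisopropylsilane
Conditions: TIPSCl, imidazole, DMF, rt
Reagents that add atoms: triisopropylsilyl chloride (TIPSCl), CC(C)[Si](Cl)(C(C)C)C(C)C
Why: Standard silylation of a phenol; the bulky, non-coordinating TIPS ether marks the oxygen that becomes O1, withstands n-BuLi and keeps lithiation away from its own ortho positions.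

Step 3
Reactants: 3 [3,5-bis(methoxymethoxy)phenoxy]triisopropylsilane; 4 (2E,6E)-farnesyl bromide
Product: 7 {4-[(2E,6E)-farnesyl]-3,5-bis(methoxymethoxy)phenoxy}triisopropylsilane, via aryllithium 5 (not isolated), via arylcopper 6 (not isolated)
Conditions: n-BuLi (1.2 equiv), THF, 0 °C; CuBr·SMe2 (1.0 equiv), −40 °C; then 4, −40 °C → rt
Reagents that add atoms: none
Why: Directed ortho-metalation at the C–H between the two MOM ethers (doubly coordinated, most acidic site), then transmetalation to monovalent copper; the arylcopper couples with the primary allylic bromide at its α-carbon (SN2) with retention of the 2E geometry.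

Step 4
Reactants: 7 {4-[(2E,6E)-farnesyl]-3,5-bis(methoxymethoxy)phenoxy}triisopropylsilane
Product: 8 4-[(2E,6E)-farnesyl]-3,5-bis(methoxymethoxy)phenol
Conditions: TBAF, THF, 0 °C; aq. NH4Cl
Reagents that add atoms: none
Why: Fluoride cleavage of the aryl silyl ether; MOM acetals and alkenes are inert, and the one hydroxyl freed is the one para to the farnesyl chain.

Step 5
Reactants: 8 4-[(2E,6E)-farnesyl]-3,5-bis(methoxymethoxy)phenol
Product: 10 3-[(2E,6E)-farnesyl]-6-hydroxy-2,4-bis(methoxymethoxy)benzaldehyde, via hydroxymethylphenol magnesium salt 9 (not isolated)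
Conditions: MgCl2 (anhydrous), Et3N, (CH2O)n, MeCN, reflux; cold aq. citric acid work-up
Reagents that add atoms: paraformaldehyde (as formaldehyde), C=O
Why: Magnesium-mediated ortho-formylation (Casnati–Skattebøl type): the magnesium phenoxide delivers formaldehyde to the ortho carbon within a chelate and the hydroxymethyl compound 9 is oxidised by a second formaldehyde through an Oppenauer-type hydride transfer. The two ortho positions of 8 are equivalent, so only the pattern of 10 can arise, and the basic medium spares MOM ethers and alkenes.

Step 6
Reactants: 11 3,5-dihydroxybenzaldehyde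
Product: 12 3,5-bis(tert-butyldimethylsilyloxy)benzaldehyde
Conditions: TBSCl, imidazole, DMF, rt
Reagents that add atoms: tert-butyldimethylsilyl chloride (TBSCl), CC(C)(C)[Si](C)(C)Cl
Why: Standard phenol silylation; silyl rather than MOM ethers are chosen for ring B because they shield the ring carbons, donate less into the ring and bring no acetal into the acid-catalysed key step.

Step 7
Reactants: 12 3,5-bis(tert-butyldimethylsilyloxy)benzaldehyde
Product: 13 3,5-bis(tert-butyldimethylsilyloxy)styrene
Conditions: Ph3PCH3Br, n-BuLi, THF, 0 °C; then 12, 0 °C → rt
Reagents that add atoms: methyltriphenylphosphonium bromide, C[P+](c1ccccc1)(c1ccccc1)c1ccccc1.[Br-]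
Why: Wittig methylenation of an aromatic aldehyde with a preformed ylide; no free base remains to attack the aryl silyl ethers.

Step 8
Reactants: 10 3-[(2E,6E)-farnesyl]-6-hydroxy-2,4-bis(methoxymethoxy)benzaldehyde; 13 3,5-bis(tert-butyldimethylsilyloxy)styrene; 14 trimethyl orthoformate
Product: 17 (2S)-2-[3,5-bis(tert-butyldimethylsilyloxy)phenyl]-6-[(2E,6E)-farnesyl]-4-methoxy-5,7-bis(methoxymethoxy)chroman (C4 epimers), via dimethyl acetal 15 (not isolated), via methoxy ortho-quinone methide 16 (not isolated)
Conditions: 3,3'-bis(2,4,6-triisopropylphenyl)-1,1'-binaphthyl-2,2'-diyl N-triflylphosphoramide (5–10 mol%; the antipode that gives the 2S chroman), 13 (4 equiv), 14 (1.5 equiv), 5 Å MS, toluene, −40 °C, slow addition of 10; Et3N quench at −40 °C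
Reagents that add atoms: none
Why: Proposed new method: the acid should first mediate acetal exchange between 10 and 14 to give 15 and then ionise 15 to the 4-methoxy ortho-quinone methide 16, which stays bound to the chiral phosphoramide anion as a hydrogen-bonded ion pair; the closest known reaction types are the achiral acid-catalysed three-component union of salicylaldehydes, orthoformates and styrenes to 4-alkoxy-2-arylchromans and the chiral N-triflylphosphoramide-catalysed [4+2] cycloaddition of ortho-quinone methides with styrenes, neither of which has been shown for a 4-alkoxy quinone methide under enantiocontrol. The pyran ring is closed by an inverse-electron-demand, asynchronous hetero-Diels–Alder reaction in which the styrene CH2 bonds to the electrophilic C4 first and the quinone methide oxygen on C8a collapses onto the developing benzylic cation, a six-membered closure that gives C3–C4 and O1–C2 with the aryl group necessarily on C2. C2 is set by the chiral counter-anion, which covers one face of 16 through the hydroxyl/oxocarbenium–phosphoramide contact so that the styrene approaches the open face in one endo orientation; C4 is not controlled and need not be, since it becomes the carbonyl carbon in step 10. The choice of oxygen is secured by the substrate, because the C8a hydroxyl is the only free phenol. Selectivity for the styrene over the trisubstituted farnesyl alkenes rests on the fourfold excess of 13, its unhindered terminal CH2, the slow addition of 10, and the meta position of the chain relative to the reacting carbon, which rules out small-ring intramolecular capture. The silyl ethers of 13 keep ring B from acting as a Friedel–Crafts nucleophile, and low temperature, methanol uptake by the sieves and an acid of only moderate strength should leave the two MOM ethers, the C4 ether of the product and the farnesyl chain untouched.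

Step 9
Reactants: 17 (2S)-2-[3,5-bis(tert-butyldimethylsilyloxy)phenyl]-6-[(2E,6E)-farnesyl]-4-methoxy-5,7-bis(methoxymethoxy)chroman (C4 epimers)
Product: 18 (2S)-2-[3,5-bis(tert-butyldimethylsilyloxy)phenyl]-6-[(2E,6E)-farnesyl]-5,7-bis(methoxymethoxy)chroman-4-ol (C4 epimers)
Conditions: CSA (10 mol%), THF/H2O 5:1, 0 °C → rt; NaHCO3 quench
Reagents that add atoms: water, O
Why: SN1 solvolysis of a benzylic ether: C4 is flanked by oxygen donors on C5, C7 and C8a, so dilute acid ionises it far more readily than the MOM acetals or aryl silyl ethers, and water in large excess captures the cation. C2 is untouched because ring B, with both oxygens meta, does not stabilise a C2 cation.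

Step 10
Reactants: 18 (2S)-2-[3,5-bis(tert-butyldimethylsilyloxy)phenyl]-6-[(2E,6E)-farnesyl]-5,7-bis(methoxymethoxy)chroman-4-ol (C4 epimers)
Product: 19 (2S)-2-[3,5-bis(tert-butyldimethylsilyloxy)phenyl]-6-[(2E,6E)-farnesyl]-5,7-bis(methoxymethoxy)chroman-4-one
Conditions: DMP, NaHCO3, CH2Cl2, 0 °C → rt
Reagents that add atoms: none
Why: Dess–Martin oxidation of a secondary benzylic alcohol under buffered, non-basic conditions; alkenes, MOM and silyl ethers are inert, both C4 epimers converge on one ketone, and the absence of base avoids retro-oxa-Michael loss of C2.

Step 11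
Reactants: 19 (2S)-2-[3,5-bis(tert-butyldimethylsilyloxy)phenyl]-6-[(2E,6E)-farnesyl]-5,7-bis(methoxymethoxy)chroman-4-one
Product: 20 (2S)-2-(3,5-dihydroxyphenyl)-5,7-dihydroxy-6-[(2E,6E)-3,7,11-trimethyldodeca-2,6,10-trien-1-yl]chroman-4-one (CNP0186816.1)
Conditions: 3 M aq. HCl/MeOH/THF, 40 °C, stopped at full conversion
Reagents that add atoms: none
Why: Acid-catalysed methanolysis removes both MOM acetals (as dimethoxymethane) and both aryl TBS ethers (as the methyl silyl ether) in one operation. The mild temperature limits cyclisation of the farnesyl chain onto the freed C5/C7 hydroxyls, and the flavanone C2 centre is stable to dilute acid.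

## Compound list

1 | phloroglucinol (benzene-1,3,5-triol) | Oc1cc(O)cc(O)c1 | starting material
2 | 3,5-bis(methoxymethoxy)phenol | COCOc1cc(O)cc(OCOC)c1 | intermediate
3 | [3,5-bis(methoxymethoxy)phenoxy]triisopropylsilane | COCOc1cc(OCOC)cc(O[Si](C(C)C)(C(C)C)C(C)C)c1 | intermediate
4 | (2E,6E)-farnesyl bromide | CC(C)=CCC/C(C)=C/CC/C(C)=C/CBr | starting material
5 | [2,6-bis(methoxymethoxy)-4-(triisopropylsilyloxy)phenyl]lithium (not isolated) | [Li]c1c(OCOC)cc(O[Si](C(C)C)(C(C)C)C(C)C)cc1OCOC | intermediate
6 | [2,6-bis(methoxymethoxy)-4-(triisopropylsilyloxy)phenyl]copper (not isolated) | [Cu]c1c(OCOC)cc(O[Si](C(C)C)(C(C)C)C(C)C)cc1OCOC | intermediate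
7 | {4-[(2E,6E)-farnesyl]-3,5-bis(methoxymethoxy)phenoxy}triisopropylsilane | CC(C)=CCC/C(C)=C/CC/C(C)=C/Cc1c(OCOC)cc(O[Si](C(C)C)(C(C)C)C(C)C)cc1OCOC | intermediate
8 | 4-[(2E,6E)-farnesyl]-3,5-bis(methoxymethoxy)phenol | CC(C)=CCC/C(C)=C/CC/C(C)=C/Cc1c(OCOC)cc(O)cc1OCOC | intermediate
9 | 4-[(2E,6E)-farnesyl]-2-(hydroxymethyl)-3,5-bis(methoxymethoxy)phenol (magnesium salt in the flask, not isolated) | CC(C)=CCC/C(C)=C/CC/C(C)=C/Cc1c(OCOC)cc(O)c(CO)c1OCOC | intermediate
10 | 3-[(2E,6E)-farnesyl]-6-hydroxy-2,4-bis(methoxymethoxy)benzaldehyde | CC(C)=CCC/C(C)=C/CC/C(C)=C/Cc1c(OCOC)cc(O)c(C=O)c1OCOC | intermediate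
11 | 3,5-dihydroxybenzaldehyde | O=Cc1cc(O)cc(O)c1 | starting material
12 | 3,5-bis(tert-butyldimethylsilyloxy)benzaldehyde | O=Cc1cc(O[Si](C)(C)C(C)(C)C)cc(O[Si](C)(C)C(C)(C)C)c1 | intermediate
13 | 3,5-bis(tert-butyldimethylsilyloxy)styrene | C=Cc1cc(O[Si](C)(C)C(C)(C)C)cc(O[Si](C)(C)C(C)(C)C)c1 | intermediate
14 | trimethyl orthoformate | COC(OC)OC | starting material
15 | 2-(dimethoxymethyl)-4-[(2E,6E)-farnesyl]-3,5-bis(methoxymethoxy)phenol (not isolated) | CC(C)=CCC/C(C)=C/CC/C(C)=C/Cc1c(OCOC)cc(O)c(C(OC)OC)c1OCOC | intermediate
16 | 4-[(2E,6E)-farnesyl]-6-(methoxymethylidene)-3,5-bis(methoxymethoxy)cyclohexa-2,4-dien-1-one (4-methoxy ortho-quinone methide, ion-paired to the catalyst, not isolated) | CC(C)=CCC/C(C)=C/CC/C(C)=C/CC1=C(OCOC)C(=COC)C(=O)C=C1OCOC | intermediate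
17 | (2S)-2-[3,5-bis(tert-butyldimethylsilyloxy)phenyl]-6-[(2E,6E)-farnesyl]-4-methoxy-5,7-bis(methoxymethoxy)chroman (C4 epimers) | CC(C)=CCC/C(C)=C/CC/C(C)=C/Cc1c(OCOC)cc2c(c1OCOC)C(OC)C[C@@H](c1cc(O[Si](C)(C)C(C)(C)C)cc(O[Si](C)(C)C(C)(C)C)c1)O2 | intermediate
18 | (2S)-2-[3,5-bis(tert-butyldimethylsilyloxy)phenyl]-6-[(2E,6E)-farnesyl]-5,7-bis(methoxymethoxy)chroman-4-ol (C4 epimers) | CC(C)=CCC/C(C)=C/CC/C(C)=C/Cc1c(OCOC)cc2c(c1OCOC)C(O)C[C@@H](c1cc(O[Si](C)(C)C(C)(C)C)cc(O[Si](C)(C)C(C)(C)C)c1)O2 | intermediate
19 | (2S)-2-[3,5-bis(tert-butyldimethylsilyloxy)phenyl]-6-[(2E,6E)-farnesyl]-5,7-bis(methoxymethoxy)chroman-4-one | CC(C)=CCC/C(C)=C/CC/C(C)=C/Cc1c(OCOC)cc2c(c1OCOC)C(=O)C[C@@H](c1cc(O[Si](C)(C)C(C)(C)C)cc(O[Si](C)(C)C(C)(C)C)c1)O2 | intermediate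
20 | (2S)-2-(3,5-dihydroxyphenyl)-5,7-dihydroxy-6-[(2E,6E)-3,7,11-trimethyldodeca-2,6,10-trien-1-yl]chroman-4-one | CC(C)=CCC/C(C)=C/CC/C(C)=C/Cc1c(O)cc2c(c1O)C(=O)C[C@@H](c1cc(O)cc(O)c1)O2 | target

## Step count and least certain steps

Total: 11 steps. Longest linear sequence: 9 steps (steps 1–5 and 8–11); steps 6–7 form the second branch.

**Step 8 (key step, beyond known chemistry).** The most likely failures are three:
- The meta-dioxygenated styrene may react too slowly with the strongly stabilised heterodiene, which is then consumed by Friedel–Crafts arylation at C8 of product already formed or by the farnesyl alkenes of a second molecule.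
- Facial discrimination may be poor, because a 4-methoxy quinone methide may sit loosely in the chiral ion pair.
- The MOM ether next to the oxocarbenium centre may be lost.

The fallback uses known chemistry, the enantioselective conjugate arylation of a chromone. It sets out from 10 and returns to the route at 19, so that steps 9 and 10 fall away.
- Addition of MeMgBr (excess, THF, 0 °C) to 10 should give the secondary alcohol 4-farnesyl-2-(1-hydroxyethyl)-3,5-bis(methoxymethoxy)phenol F1.
- MnO2 in CH2Cl2 should oxidise it to the acetophenone 1-[3-farnesyl-6-hydroxy-2,4-bis(methoxymethoxy)phenyl]ethanone F2.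
- Condensation with N,N-dimethylformamide dimethyl acetal should give the enaminone (E)-3-(dimethylamino)-1-[3-farnesyl-6-hydroxy-2,4-bis(methoxymethoxy)phenyl]prop-2-en-1-one F3.
- On silica gel or with PPTS this should close, with loss of dimethylamine, to the chromone 6-farnesyl-5,7-bis(methoxymethoxy)-4H-chromen-4-one F4.
- Ring B would come from commercial 5-bromoresorcinol: silylation to 1-bromo-3,5-bis(tert-butyldimethylsilyloxy)benzene F5, then bromine–lithium exchange and borylation with B(OiPr)3 to the boronic acid [3,5-bis(tert-butyldimethylsilyloxy)phenyl]boronic acid F6.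
- Conjugate addition of F6 to F4 with Pd(OCOCF3)2 (divalent palladium) and the appropriate enantiomer of 4-tert-butyl-2-(pyridin-2-yl)-4,5-dihydrooxazole in aqueous 1,2-dichloroethane at 60 °C should give 19 directly, with C2 set by the ligand.

**Step 3.** The coupling may proceed with allylic transposition (attack at the γ-carbon of 4 giving the branched isomer), with erosion of the 2E geometry, or with incomplete lithiation. The fallback replaces the copper-mediated substitution by a palladium cross-coupling. It sets out from 3 and returns at 7. The aryllithium 5 is quenched with Bu3SnCl to give the stannane tributyl[2,6-bis(methoxymethoxy)-4-(triisopropylsilyloxy)phenyl]stannane F7, which is coupled with 4 under Stille conditions (Pd(PPh3)4, zerovalent palladium, DMF, 60 °C). The π-allyl intermediate should be attacked at its less hindered terminus to give 7.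

**Step 9.** After ionisation at C4, loss of a C3 proton (elimination to the 2H-chromene) or capture of the cation by C8 of a second molecule may compete with capture by water, and prolonged exposure may begin to remove MOM groups. The fallback avoids the free cation and the alcohol altogether. It sets out from 17 and returns at 19. DDQ in CH2Cl2/pH 7 buffer at 0 °C should abstract the C4 hydride of the electron-rich benzylic methyl ether, and water then converts the oxocarbenium ion into the ketone, so that steps 9 and 10 are replaced by one oxidation. It makes no compound outside the list (entry F0). The point to watch would be hydride abstraction at the benzylic–allylic CH2 of the farnesyl chain.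

**Step 11.** Acid-promoted cyclisation of the farnesyl chain onto the freed C5 or C7 hydroxyl (chroman formation), or slow desilylation that forces longer exposure to acid, may lower the yield. The fallback separates the two deprotections and avoids protic acid. It sets out from 19 and returns at 20. TMSOTf with 2,2'-bipyridyl in MeCN at 0 °C, followed by water, should cleave the aromatic MOM ethers under buffered conditions to give (2S)-2-[3,5-bis(tert-butyldimethylsilyloxy)phenyl]-6-farnesyl-5,7-dihydroxychroman-4-one F8. Et3N·3HF in THF at rt then removes the two silyl groups without generating phenoxide base, giving 20.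

## Further compounds

F1 | step 8 | 4-[(2E,6E)-farnesyl]-2-(1-hydroxyethyl)-3,5-bis(methoxymethoxy)phenol | CC(C)=CCC/C(C)=C/CC/C(C)=C/Cc1c(OCOC)cc(O)c(C(C)O)c1OCOC
F2 | step 8 | 1-[3-[(2E,6E)-farnesyl]-6-hydroxy-2,4-bis(methoxymethoxy)phenyl]ethanone | CC(C)=CCC/C(C)=C/CC/C(C)=C/Cc1c(OCOC)cc(O)c(C(C)=O)c1OCOC
F3 | step 8 | (E)-3-(dimethylamino)-1-[3-[(2E,6E)-farnesyl]-6-hydroxy-2,4-bis(methoxymethoxy)phenyl]prop-2-en-1-one | CC(C)=CCC/C(C)=C/CC/C(C)=C/Cc1c(OCOC)cc(O)c(C(=O)/C=C/N(C)C)c1OCOC
F4 | step 8 | 6-[(2E,6E)-farnesyl]-5,7-bis(methoxymethoxy)-4H-chromen-4-one | CC(C)=CCC/C(C)=C/CC/C(C)=C/Cc1c(OCOC)cc2occc(=O)c2c1OCOC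
F5 | step 8 | 1-bromo-3,5-bis(tert-butyldimethylsilyloxy)benzene | Brc1cc(O[Si](C)(C)C(C)(C)C)cc(O[Si](C)(C)C(C)(C)C)c1
F6 | step 8 | [3,5-bis(tert-butyldimethylsilyloxy)phenyl]boronic acid | OB(O)c1cc(O[Si](C)(C)C(C)(C)C)cc(O[Si](C)(C)C(C)(C)C)c1
F7 | step 3 | tributyl[2,6-bis(methoxymethoxy)-4-(triisopropylsilyloxy)phenyl]stannane | CCCC[Sn](CCCC)(CCCC)c1c(OCOC)cc(O[Si](C(C)C)(C(C)C)C(C)C)cc1OCOC
F0 | step 9 | none | none
F8 | step 11 | (2S)-2-[3,5-bis(tert-butyldimethylsilyloxy)phenyl]-6-[(2E,6E)-farnesyl]-5,7-dihydroxychroman-4-one | CC(C)=CCC/C(C)=C/CC/C(C)=C/Cc1c(O)cc2c(c1O)C(=O)C[C@@H](c1cc(O[Si](C)(C)C(C)(C)C)cc(O[Si](C)(C)C(C)(C)C)c1)O2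
A1 | alternative 1 | (3R)-1-[3-farnesyl-6-hydroxy-2,4-bis(methoxymethoxy)phenyl]-3-[3,5-bis(methoxymethoxy)phenyl]-3-(triisopropylsilyloxy)propan-1-one | CC(C)=CCC/C(C)=C/CC/C(C)=C/Cc1c(OCOC)cc(O)c(c1OCOC)C(=O)C[C@H](c1cc(OCOC)cc(OCOC)c1)O[Si](C(C)C)(C(C)C)C(C)C
A2 | alternative 1 | 4-[(2E,6E)-farnesyl]-3,5-bis(methoxymethoxy)-2-(trimethylsilyl)phenyl trifluoromethanesulfonate | CC(C)=CCC/C(C)=C/CC/C(C)=C/Cc1c(OCOC)cc(OS(=O)(=O)C(F)(F)F)c([Si](C)(C)C)c1OCOC
A3 | alternative 1 | (3R)-3-[3,5-bis(methoxymethoxy)phenyl]-3-(triisopropylsilyloxy)propanoic acid | OC(=O)C[C@H](c1cc(OCOC)cc(OCOC)c1)O[Si](C(C)C)(C(C)C)C(C)C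
A4 | alternative 2 | 4-[(2E,6E)-farnesyl]-3,5-bis(triisopropylsilyloxy)phenol | CC(C)=CCC/C(C)=C/CC/C(C)=C/Cc1c(O[Si](C(C)C)(C(C)C)C(C)C)cc(O)cc1O[Si](C(C)C)(C(C)C)C(C)C
A5 | alternative 2 | 2-[(2E,6E)-farnesyl]-3-(triisopropylsilyloxy)cyclobut-2-en-1-one | CC(C)=CCC/C(C)=C/CC/C(C)=C/CC1=C(O[Si](C(C)C)(C(C)C)C(C)C)CC1=O
A6 | alternative 2 | (triisopropylsilyloxy)acetylene | C#CO[Si](C(C)C)(C(C)C)C(C)C
A7 | alternative 3 | (2S)-6-farnesyl-5,7,3',5'-tetrakis(tert-butyldimethylsilyloxy)flavanone | CC(C)=CCC/C(C)=C/CC/C(C)=C/Cc1c(O[Si](C)(C)C(C)(C)C)cc2c(c1O[Si](C)(C)C(C)(C)C)C(=O)C[C@@H](c1cc(O[Si](C)(C)C(C)(C)C)cc(O[Si](C)(C)C(C)(C)C)c1)O2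
A8 | alternative 3 | 1-[2-{[3,5-bis(tert-butyldimethylsilyloxy)phenyl]methoxy}-4,6-bis(tert-butyldimethylsilyloxy)-5-[(2E,6E)-farnesyl]phenyl]-2-diazoethanone | CC(C)=CCC/C(C)=C/CC/C(C)=C/Cc1c(O[Si](C)(C)C(C)(C)C)cc(OCc2cc(O[Si](C)(C)C(C)(C)C)cc(O[Si](C)(C)C(C)(C)C)c2)c(C(=O)C=[N+]=[N-])c1O[Si](C)(C)C(C)(C)C
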